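The data are simulated with made-up constants, noise included.

| setting | north | east | flask |
|---|---|---|---|
| J | 0.40 M (fed, over 2.5 s) | 0.80 M (fed, over 2.5 s) | 0.40 M (fed, over 2.5 s) |
| G | 0.72 M | 0.72 M | 0.720 M |
| remark | the very flask that is asked about, followed so far | run made earlier |  |
| time |  |  | 15 min |
| volume of the second phase over the first |  |  | 0.25 |

north run (percent of the J charged)

| time / s | L / % | J / % |
|---|---|---|
| 10.0 | 18.7 | 69.9 |
| 25.0 | 35.0 | 33.5 |
| 50.0 | 40.2 | 9.6 |
| 80.0 | 35.5 | 3.2 |
| 120 | 29.2 | 1.4 |

east run (percent of the J charged)

| time / min | L / % | J / % |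
|---|---|---|
| 2.00 | 21.4 | 3.2 |
| 4.00 | 10.5 | 0.1 |
| 6.00 | 0.6 | 0.8 |
| 8.00 | 0.6 | 0 |
| 10.0 | 0 | 0 |

(each reading ± 1 percentage point)

- a species is counted by the J in it: one Q counts as two
- amounts and yields of L count E and X too
- in the second phase: G, E; everything else is in the first
- charges count per volume of the first phase; a concentration in a rate is the amount of a species over the volume of its own phase; every rate counts per litre of the first phase
- given per volume of solution although it is solid: X
- the analysis behind the earlier runs scatters by 1 percentage point, standard deviation
- on the list of suspects stand: Z <-> G; J + Z -> L; L <-> E; L -> D; J + L -> Q; X <-> L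
- the earlier runs hold the two phases in the same ratio of volumes as the flask asked about

* when, up to 15 min, the flask holds most L
* the amount of L, in percent of the J charged, at that time

If the J that reacted in the north flask stayed as L, its L would mirror its J, and the kept share would be 1; I used that case as the zero of my scale. At 10.0 s the kept share was already 0.621, and up to 25.0 s L climbed at 4.35 mM s⁻¹.

For the falling side I turned to the east run, where J was down to 3.2% at 2.00 min:

drain = fall of L × charge ÷ interval = 0.727 mM s⁻¹

I named this steady molar fall of L, taken as zero-order, the drain. The north run, with half that charge, ended by falling 0.630 mM s⁻¹, so I used the drain there too.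

J meanwhile decayed in a pseudo-first-order way, at 0.0500 s⁻¹ between the second and third readings. Adding the drain back over that stretch gave the kept share:

kept share = (rise of L + drain × interval) ÷ J consumed = 0.408

The top comes where the making of L meets the drain:

J at the top = drain ÷ (decay constant × kept share × charge) = 8.92%

J reaches that at 0.858 min. I committed to that time and to the 40.2% read nearby. From there the drain brings L down to a level of zero at about 4.55 min.

The forecast gave 0.78 min and 40.5%, on the ground “This looks zero-order”.

The flask held most L at 0.822 min, namely 39.6%.

    Z ⇌ G, rate k1*([Z] - [G]/K1) per volume of the first phase (partition coefficient = 2.60, kL = 0.107 s⁻¹)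
    J + Z → L (k = 0.120 M⁻¹ s⁻¹)
    L ⇌ E, rate k3*([L] - [E]/K3) per volume of the first phase (partition coefficient = 0.782, kL = 0.152 s⁻¹)
    L → D (k = 0.0193 s⁻¹)
    J + L → Q (k = 0.222 M⁻¹ s⁻¹)
    X ⇌ L, rate k6*(cs6 - [L]) while solid is left; crystals form when [L] > cs6 (solubility = 49.0 mM, k = 1.34 s⁻¹)

At 0.822 min, crystals X held 25.0% of the J charged, and this amount is counted within that L. At the drain, the best amount lasts 3.64 min, and the flask held 0.189% at 7.50 min. The neighbour charged with 0.68 M of J reached 32.7%, which the drain would empty in 5.10 min, and it held 0% at 15.0 min.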